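**Retrosynthetic overview**
- The target is the (2S)-flavanone; the last operation removes three methoxymethyl (MOM) groups.
- Ring C is the only ring that is built. Its O1–C8a and C4–C4a bonds form in one operation: a ring-A aryne (triple bond C4a–C8a) takes up the oxygen of an (S)-β-oxido Weinreb amide at C8a, and the aryl anion at C4a then closes the ring on the amide carbon C4.
- Enabling feature: in ring A the ether oxygen O1 (on C8a) and the acyl carbon C4 (on C4a) sit on neighbouring ring carbons, and C4a is flanked by the C5 oxygen. An aryne with an alkoxy group on C5 accepts a nucleophile at C8a and an electrophile at C4a in exactly this sense.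
- The aryne precursor (ortho-silylaryl triflate) comes from phloroglucinol by two carbamate-directed ortho-metalations. The ring-B partner comes from 3,4-dihydroxybenzaldehyde by aromatic Claisen rearrangement (2′-prenyl), aldol/oxidation and asymmetric transfer hydrogenation, which sets C2.
- Rings A and B are bought as arenes; ring C is formed in step 15.

Key step: step 15

Remark on the chemistry: positions follow flavanone numbering (O1, C2, C3, C4, C4a, C5–C8, C8a; ring B primed). MOM = methoxymethyl, prenyl = 3-methylbut-2-en-1-yl. The facial sense of step 13 is assigned by analogy with simple aryl ketones and would be confirmed on the carbinol before it is carried on.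

**Route**

Step 1
Reactants: 1 phloroglucinol (benzene-1,3,5-triol)
Product: 2 3,5-bis(methoxymethoxy)phenol
Conditions: MOMCl (2.0 equiv), iPr2NEt, THF, 0 °C → rt
Reagents that add atoms: chloromethyl methyl ether (MOMCl), COCCl
Why: Williamson-type O-alkylation of a triol whose three hydroxyl groups are equivalent, so the bis-ether is a single compound that should be separable from the mono- and tris-ethers, which can be recycled.

Step 2
Reactants: 2 3,5-bis(methoxymethoxy)phenol
Product: 3 3,5-bis(methoxymethoxy)phenyl N,N-diethylcarbamate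
Conditions: Et2NCOCl, K2CO3, MeCN, 80 °C
Reagents that add atoms: N,N-diethylcarbamoyl chloride, CCN(CC)C(Cl)=O
Why: O-carbamoylation of the phenoxide installs the strongest ortho-directing group for the two metalations that follow.

Step 3
Reactants: 3 3,5-bis(methoxymethoxy)phenyl N,N-diethylcarbamate
Product: 5 3,5-bis(methoxymethoxy)-2-(trimethylsilyl)phenyl N,N-diethylcarbamate, via ortho-lithiated carbamate 4 (not isolated)
Conditions: s-BuLi, TMEDA, THF, –78 °C; then Me3SiCl, –78 °C → rt
Reagents that add atoms: chlorotrimethylsilane, C[Si](C)(C)Cl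
Why: Directed ortho-metalation, in which the carbamate and the neighbouring OMOM group together direct s-BuLi to the carbon between them (the two such carbons are equivalent) in preference to the carbon between the two OMOM groups, followed by C-silylation of the aryllithium.

Step 4
Reactants: 5 3,5-bis(methoxymethoxy)-2-(trimethylsilyl)phenyl N,N-diethylcarbamate
Product: 7 3,5-bis(methoxymethoxy)-2-(3-methylbut-2-en-1-yl)-6-(trimethylsilyl)phenyl N,N-diethylcarbamate, via second ortho-lithiated carbamate 6 (not isolated)
Conditions: s-BuLi, TMEDA, THF, –78 °C; then CuBr·SMe2 (cat.), prenyl bromide, –78 → –20 °C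
Reagents that add atoms: prenyl bromide (1-bromo-3-methylbut-2-ene), CC(C)=CCBr
Why: Second directed ortho-metalation at the only remaining carbon flanked by the carbamate, followed by copper-catalysed allylic substitution at the primary carbon of prenyl bromide; the silyl group goes in first so that no benzylic-allylic CH2 is present during either metalation.

Step 5
Reactants: 7 3,5-bis(methoxymethoxy)-2-(3-methylbut-2-en-1-yl)-6-(trimethylsilyl)phenyl N,N-diethylcarbamate
Product: 8 3,5-bis(methoxymethoxy)-2-(3-methylbut-2-en-1-yl)-6-(trimethylsilyl)phenol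
Conditions: LiAlH4, THF, 0 → 60 °C; then H2O
Reagents that add atoms: none
Why: Reductive cleavage of the aryl carbamate by hydride attack at its carbonyl group should free the phenol without touching the aryl–silicon bond, the acetals or the trisubstituted alkene.

Step 6
Reactants: 8 3,5-bis(methoxymethoxy)-2-(3-methylbut-2-en-1-yl)-6-(trimethylsilyl)phenol
Product: 9 3,5-bis(methoxymethoxy)-2-(3-methylbut-2-en-1-yl)-6-(trimethylsilyl)phenyl trifluoromethanesulfonate
Conditions: Tf2O, pyridine, CH2Cl2, 0 °C
Reagents that add atoms: trifluoromethanesulfonic anhydride, O=S(=O)(OS(=O)(=O)C(F)(F)F)C(F)(F)F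
Why: O-sulfonylation of the phenol gives the ortho-silylaryl triflate, the standard fluoride-triggered aryne precursor.

Step 7
Reactants: 10 3,4-dihydroxybenzaldehyde
Product: 11 3-hydroxy-4-(methoxymethoxy)benzaldehyde
Conditions: MOMCl (1.0 equiv), K2CO3 (1.0 equiv), acetone, rt
Reagents that add atoms: chloromethyl methyl ether (MOMCl), COCCl
Why: Regioselective Williamson etherification, since the 4-OH para to the formyl group is the more acidic and one equivalent of weak base should place the MOM group there.

Step 8
Reactants: 11 3-hydroxy-4-(methoxymethoxy)benzaldehyde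
Product: 12 4-(methoxymethoxy)-3-[(2-methylbut-3-en-2-yl)oxy]benzaldehyde
Conditions: methyl 2-methylbut-3-en-2-yl carbonate, Pd(PPh3)4 (cat.), THF, 0 °C
Reagents that add atoms: methyl 2-methylbut-3-en-2-yl carbonate, COC(=O)OC(C)(C)C=C
Why: Palladium-catalysed decarboxylative allylic etherification (Tsuji–Trost type), in which the phenoxide attacks the more substituted terminus of the 1,1-dimethylallyl palladium complex under kinetic control at low temperature to give the tertiary ether.

Step 9
Reactants: 12 4-(methoxymethoxy)-3-[(2-methylbut-3-en-2-yl)oxy]benzaldehyde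
Product: 13 3-hydroxy-4-(methoxymethoxy)-2-(3-methylbut-2-en-1-yl)benzaldehyde
Conditions: toluene, 120 °C (sealed tube)
Reagents that add atoms: none
Why: Aromatic Claisen rearrangement ([3,3]-sigmatropic) to C2, the only free ortho position of the ether oxygen, in which the allylic transposition turns the 1,1-dimethylallyl ether into the C-prenyl group before tautomerisation to the phenol.

Step 10
Reactants: 13 3-hydroxy-4-(methoxymethoxy)-2-(3-methylbut-2-en-1-yl)benzaldehyde
Product: 14 3-methoxy-4-(methoxymethoxy)-2-(3-methylbut-2-en-1-yl)benzaldehyde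
Conditions: MeI, K2CO3, DMF, rt
Reagents that add atoms: iodomethane, CI
Why: Williamson O-methylation of the phenol fixes the 3′-methoxy group of the target.

Step 11
Reactants: 14 3-methoxy-4-(methoxymethoxy)-2-(3-methylbut-2-en-1-yl)benzaldehyde; 15 N-methoxy-N-methylacetamide
Product: 17 rac-3-hydroxy-N-methoxy-3-[3-methoxy-4-(methoxymethoxy)-2-(3-methylbut-2-en-1-yl)phenyl]-N-methylpropanamide, via lithium enolate 16 (not isolated)
Conditions: LiN(iPr)2, THF, –78 °C; then 14, –78 °C; then H2O
Reagents that add atoms: none
Why: Aldol addition of the lithium enolate of the Weinreb acetamide to the aldehyde; the carbinol is made as a racemate because it is oxidised in the next step.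

Step 12
Reactants: 17 rac-3-hydroxy-N-methoxy-3-[3-methoxy-4-(methoxymethoxy)-2-(3-methylbut-2-en-1-yl)phenyl]-N-methylpropanamide
Product: 18 N-methoxy-3-[3-methoxy-4-(methoxymethoxy)-2-(3-methylbut-2-en-1-yl)phenyl]-N-methyl-3-oxopropanamide
Conditions: Dess–Martin periodinane, CH2Cl2, 0 °C → rt
Reagents that add atoms: none
Why: Dess–Martin oxidation of the benzylic alcohol to the aryl ketone under near-neutral conditions that should leave the alkene and the acetals untouched.

Step 13
Reactants: 18 N-methoxy-3-[3-methoxy-4-(methoxymethoxy)-2-(3-methylbut-2-en-1-yl)phenyl]-N-methyl-3-oxopropanamide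
Product: 19 (3S)-3-hydroxy-N-methoxy-3-[3-methoxy-4-(methoxymethoxy)-2-(3-methylbut-2-en-1-yl)phenyl]-N-methylpropanamide
Conditions: RuCl(p-cymene)[(S,S)-TsDPEN] (cat.), HCO2H–Et3N (5:2), CH2Cl2, 30 °C
Reagents that add atoms: none
Why: Noyori–Ikariya asymmetric transfer hydrogenation of an aryl ketone, in which the (S,S)-TsDPEN ligand should deliver hydride to the face that gives the (S)-benzylic alcohol (the later C2 stereocentre), while isolated alkenes are not reduced.

Step 14
Reactants: 19 (3S)-3-hydroxy-N-methoxy-3-[3-methoxy-4-(methoxymethoxy)-2-(3-methylbut-2-en-1-yl)phenyl]-N-methylpropanamide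
Product: 20 (3S)-N-methoxy-3-[3-methoxy-4-(methoxymethoxy)-2-(3-methylbut-2-en-1-yl)phenyl]-N-methyl-3-[(trimethylsilyl)oxy]propanamide
Conditions: Me3SiCl, imidazole, CH2Cl2, 0 °C
Reagents that add atoms: chlorotrimethylsilane, C[Si](C)(C)Cl
Why: O-silylation of the secondary alcohol gives a proton-free precursor of the alkoxide that fluoride unmasks in the next step; the stereocentre is not involved.

Step 15
Reactants: 20 (3S)-N-methoxy-3-[3-methoxy-4-(methoxymethoxy)-2-(3-methylbut-2-en-1-yl)phenyl]-N-methyl-3-[(trimethylsilyl)oxy]propanamide; 9 3,5-bis(methoxymethoxy)-2-(3-methylbut-2-en-1-yl)-6-(trimethylsilyl)phenyl trifluoromethanesulfonate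
Product: 24 (2S)-5,7-bis(methoxymethoxy)-2-[3-methoxy-4-(methoxymethoxy)-2-(3-methylbut-2-en-1-yl)phenyl]-8-(3-methylbut-2-en-1-yl)chroman-4-one, via potassium alkoxide 21 (not isolated), via aryne 22 (not isolated), via tetrahedral adduct 23 (not isolated)
Conditions: 9 (1.5 equiv), KF, 18-crown-6, THF, –20 → 0 °C; then AcOH, –20 °C
Reagents that add atoms: none
Why: Proposed new method: fluoride removes both silyl groups, so that aryne 22 and the proton-free potassium alkoxide 21 arise together; the alkoxide oxygen adds to C8a of the aryne and the aryl anion left at C4a attacks the tethered Weinreb amide, forming the C4–C4a bond and closing ring C in a 6-exo-trig mode to the tetrahedral adduct 23, which gives the ketone only on the cold acetic acid quench. The closest known reaction types are the fluoride-mediated annulation of arynes with salicylates to xanthones (O-arylation followed by acyl capture of the aryl anion), the acyl-alkylation of 3,5-dialkoxybenzynes and the O–H insertion of aliphatic alcohols into arynes; what is new is an aliphatic β-silyloxy Weinreb amide as the donor of the oxygen and the acyl carbon. Regioselectivity is needed and is set by the groups beside the triple bond: the C5 OMOM oxygen next to C4a polarises and distorts the aryne so that the nucleophile attacks the far carbon C8a and the negative charge builds up at C4a beside oxygen, while the C8 prenyl group beside C8a is only a steric penalty. No stereocentre is created in ring C; C2 comes from 19 with its C–O bond untouched, so the S configuration should be retained. Chemoselectivity for carbonyl attack over proton transfer is secured by the absence of O–H and N–H protons and by the six-membered transition state, and the tetrahedral adduct keeps the enolisable ketone masked, which should block retro-oxa-Michael racemisation under the basic conditions.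

Step 16
Reactants: 24 (2S)-5,7-bis(methoxymethoxy)-2-[3-methoxy-4-(methoxymethoxy)-2-(3-methylbut-2-en-1-yl)phenyl]-8-(3-methylbut-2-en-1-yl)chroman-4-one
Product: 25 (2S)-5,7-dihydroxy-2-[4-hydroxy-3-methoxy-2-(3-methylbut-2-en-1-yl)phenyl]-8-(3-methylbut-2-en-1-yl)chroman-4-one (CNP0282226.1)
Conditions: HCl (3 M aq.), MeOH, 40 °C
Reagents that add atoms: none
Why: Acid-catalysed acetal exchange with methanol (MOM cleavage) frees the three phenols; flavanones should hold their C2 configuration under mild acid, whereas base would open ring C, and moderate acidity and temperature should spare the prenyl groups.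

**Compound list**

1 | phloroglucinol | Oc1cc(O)cc(O)c1 | starting material
2 | 3,5-bis(methoxymethoxy)phenol | COCOc1cc(O)cc(OCOC)c1 | intermediate
3 | 3,5-bis(methoxymethoxy)phenyl N,N-diethylcarbamate | CCN(CC)C(=O)Oc1cc(OCOC)cc(OCOC)c1 | intermediate
4 | 2-lithio-3,5-bis(methoxymethoxy)phenyl N,N-diethylcarbamate | [Li]c1c(OC(=O)N(CC)CC)cc(OCOC)cc1OCOC | intermediate
5 | 3,5-bis(methoxymethoxy)-2-(trimethylsilyl)phenyl N,N-diethylcarbamate | C[Si](C)(C)c1c(OC(=O)N(CC)CC)cc(OCOC)cc1OCOC | intermediate
6 | 6-lithio-3,5-bis(methoxymethoxy)-2-(trimethylsilyl)phenyl N,N-diethylcarbamate | C[Si](C)(C)c1c(OC(=O)N(CC)CC)c([Li])c(OCOC)cc1OCOC | intermediate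
7 | 3,5-bis(methoxymethoxy)-2-(3-methylbut-2-en-1-yl)-6-(trimethylsilyl)phenyl N,N-diethylcarbamate | C[Si](C)(C)c1c(OC(=O)N(CC)CC)c(CC=C(C)C)c(OCOC)cc1OCOC | intermediate
8 | 3,5-bis(methoxymethoxy)-2-(3-methylbut-2-en-1-yl)-6-(trimethylsilyl)phenol | C[Si](C)(C)c1c(O)c(CC=C(C)C)c(OCOC)cc1OCOC | intermediate
9 | 3,5-bis(methoxymethoxy)-2-(3-methylbut-2-en-1-yl)-6-(trimethylsilyl)phenyl trifluoromethanesulfonate | C[Si](C)(C)c1c(OS(=O)(=O)C(F)(F)F)c(CC=C(C)C)c(OCOC)cc1OCOC | intermediate
10 | 3,4-dihydroxybenzaldehyde | O=Cc1ccc(O)c(O)c1 | starting material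
11 | 3-hydroxy-4-(methoxymethoxy)benzaldehyde | COCOc1ccc(C=O)cc1O | intermediate
12 | 4-(methoxymethoxy)-3-[(2-methylbut-3-en-2-yl)oxy]benzaldehyde | COCOc1ccc(C=O)cc1OC(C)(C)C=C | intermediate
13 | 3-hydroxy-4-(methoxymethoxy)-2-(3-methylbut-2-en-1-yl)benzaldehyde | COCOc1ccc(C=O)c(CC=C(C)C)c1O | intermediate
14 | 3-methoxy-4-(methoxymethoxy)-2-(3-methylbut-2-en-1-yl)benzaldehyde | COCOc1ccc(C=O)c(CC=C(C)C)c1OC | intermediate
15 | N-methoxy-N-methylacetamide | CC(=O)N(C)OC | starting material
16 | lithium enolate of N-methoxy-N-methylacetamide | C=C(O[Li])N(C)OC | intermediate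
17 | rac-3-hydroxy-N-methoxy-3-[3-methoxy-4-(methoxymethoxy)-2-(3-methylbut-2-en-1-yl)phenyl]-N-methylpropanamide | COCOc1ccc(C(O)CC(=O)N(C)OC)c(CC=C(C)C)c1OC | intermediate
18 | N-methoxy-3-[3-methoxy-4-(methoxymethoxy)-2-(3-methylbut-2-en-1-yl)phenyl]-N-methyl-3-oxopropanamide | COCOc1ccc(C(=O)CC(=O)N(C)OC)c(CC=C(C)C)c1OC | intermediate
19 | (3S)-3-hydroxy-N-methoxy-3-[3-methoxy-4-(methoxymethoxy)-2-(3-methylbut-2-en-1-yl)phenyl]-N-methylpropanamide | COc1c(OCOC)ccc([C@@H](O)CC(=O)N(C)OC)c1CC=C(C)C | intermediate
20 | (3S)-N-methoxy-3-[3-methoxy-4-(methoxymethoxy)-2-(3-methylbut-2-en-1-yl)phenyl]-N-methyl-3-[(trimethylsilyl)oxy]propanamide | COc1c(OCOC)ccc([C@@H](O[Si](C)(C)C)CC(=O)N(C)OC)c1CC=C(C)C | intermediate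
21 | potassium (1S)-3-[methoxy(methyl)amino]-1-[3-methoxy-4-(methoxymethoxy)-2-(3-methylbut-2-en-1-yl)phenyl]-3-oxopropan-1-olate | COc1c(OCOC)ccc([C@@H]([O-])CC(=O)N(C)OC)c1CC=C(C)C.[K+] | intermediate
22 | 3,5-bis(methoxymethoxy)-6-(3-methylbut-2-en-1-yl)benzyne (1,2-didehydrobenzene) | COCOC1=CC(OCOC)=C(CC=C(C)C)C#C1 | intermediate
23 | potassium (2S)-4-[methoxy(methyl)amino]-5,7-bis(methoxymethoxy)-2-[3-methoxy-4-(methoxymethoxy)-2-(3-methylbut-2-en-1-yl)phenyl]-8-(3-methylbut-2-en-1-yl)chroman-4-olate | COc1c(OCOC)ccc([C@@H]2CC([O-])(N(C)OC)c3c(OCOC)cc(OCOC)c(CC=C(C)C)c3O2)c1CC=C(C)C.[K+] | intermediate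
24 | (2S)-5,7-bis(methoxymethoxy)-2-[3-methoxy-4-(methoxymethoxy)-2-(3-methylbut-2-en-1-yl)phenyl]-8-(3-methylbut-2-en-1-yl)chroman-4-one | COc1c(OCOC)ccc([C@@H]2CC(=O)c3c(OCOC)cc(OCOC)c(CC=C(C)C)c3O2)c1CC=C(C)C | intermediate
25 | (2S)-5,7-dihydroxy-2-[4-hydroxy-3-methoxy-2-(3-methylbut-2-en-1-yl)phenyl]-8-(3-methylbut-2-en-1-yl)chroman-4-one | COc1c(O)ccc([C@@H]2CC(=O)c3c(O)cc(O)c(CC=C(C)C)c3O2)c1CC=C(C)C | target

**Summary**

Total step count: 16. Longest linear sequence: 10 steps (steps 7 to 16).

**Steps most likely to fail**

1. Step 15 (Proposed new method). What may go wrong: proton transfer to the aryl anion (from the α-CH2 of the amide or from traces of water) before it reaches the carbonyl group, so that only O-arylation takes place; retro-aldol cleavage of the free alkoxide with loss of material and of enantiopurity; addition of the alkoxide at C4a if crowding by the C8 prenyl group outweighs the electronic bias. Fallback with known chemistry, setting out from 14 and 9 and coming back at 24: 14 is condensed with malonic acid (pyridine, piperidine, 90 °C; Knoevenagel–Doebner) to (E)-3-[3-methoxy-4-(methoxymethoxy)-2-(3-methylbut-2-en-1-yl)phenyl]prop-2-enoic acid F1. F1 and 9 are then heated with CsF in THF at 125 °C. Under these conditions the known insertion of an aryne into the C–O bond of a carboxylic acid (carboxylate addition at C8a, acyl shift to C4a, governed by the same C5 OMOM group) gives the 2′-hydroxychalcone phenoxide, which closes in the flask by oxa-Michael addition to the racemic flavanone rac-5,7-bis(methoxymethoxy)-2-[3-methoxy-4-(methoxymethoxy)-2-(3-methylbut-2-en-1-yl)phenyl]-8-(3-methylbut-2-en-1-yl)chroman-4-one F2. Preparative chromatography of F2 on a chiral stationary phase then gives the (S)-enantiomer 24.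

2. Step 4. What may go wrong: allylic substitution through the tertiary terminus of the prenyl electrophile, or halogen–metal exchange and homocoupling in place of substitution, at a crowded aryl–metal centre. Fallback setting out from 5 and coming back at 7: 5 is metalated as before and the aryllithium 6 is quenched with allyl bromide (a symmetrical allyl unit, so the terminus no longer matters) to give 2-allyl-3,5-bis(methoxymethoxy)-6-(trimethylsilyl)phenyl N,N-diethylcarbamate F3. Olefin cross-metathesis of F3 with 2-methylbut-2-ene (second-generation Grubbs catalyst, CH2Cl2, 40 °C) then builds the prenyl group and gives 7.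

3. Step 8. What may go wrong: attack of the phenoxide at the unsubstituted allyl terminus, or isomerisation of the tertiary ether to the linear prenyl ether, which on rearrangement would place the wrong (1,1-dimethylallyl) group on C2′; loss of the tertiary allyl group by ionisation during heating in step 9 belongs to the same weakness. Fallback setting out from 11 and coming back at 14: 11 is O-allylated (allyl bromide, K2CO3, DMF) to 3-(allyloxy)-4-(methoxymethoxy)benzaldehyde F4. Aromatic Claisen rearrangement (N,N-diethylaniline, 190 °C) to the only free ortho position gives 2-allyl-3-hydroxy-4-(methoxymethoxy)benzaldehyde F5. O-Methylation (MeI, K2CO3, DMF) gives 2-allyl-3-methoxy-4-(methoxymethoxy)benzaldehyde F6. Cross-metathesis of F6 with 2-methylbut-2-ene (second-generation Grubbs catalyst, CH2Cl2, 40 °C) gives 14.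

**Further compounds**

F1 | step 15 | (E)-3-[3-methoxy-4-(methoxymethoxy)-2-(3-methylbut-2-en-1-yl)phenyl]prop-2-enoic acid | COc1c(OCOC)ccc(/C=C/C(=O)O)c1CC=C(C)C
F2 | step 15 | rac-5,7-bis(methoxymethoxy)-2-[3-methoxy-4-(methoxymethoxy)-2-(3-methylbut-2-en-1-yl)phenyl]-8-(3-methylbut-2-en-1-yl)chroman-4-one | COc1c(OCOC)ccc(C2CC(=O)c3c(OCOC)cc(OCOC)c(CC=C(C)C)c3O2)c1CC=C(C)C
F3 | step 4 | 2-allyl-3,5-bis(methoxymethoxy)-6-(trimethylsilyl)phenyl N,N-diethylcarbamate | C=CCc1c(OCOC)cc(OCOC)c([Si](C)(C)C)c1OC(=O)N(CC)CC
F4 | step 8 | 3-(allyloxy)-4-(methoxymethoxy)benzaldehyde | C=CCOc1cc(C=O)ccc1OCOC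
F5 | step 8 | 2-allyl-3-hydroxy-4-(methoxymethoxy)benzaldehyde | C=CCc1c(C=O)ccc(OCOC)c1O
F6 | step 8 | 2-allyl-3-methoxy-4-(methoxymethoxy)benzaldehyde | C=CCc1c(C=O)ccc(OCOC)c1OC
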